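## Structural features

The target is a 3,3a-dihydrobenzofuran-6(2H)-one: a five-membered cyclic ether (O1, C2, C3, C3a, C7a) fused through the C3a–C7a bond to a six-membered cross-conjugated dienone (C4=C5, C6=O, C7=C7a). C2 carries a 3,4,5-trimethoxyphenyl group, C3 a methyl group, the ring-fusion carbon C3a an allyl group and C5 a methoxy group. With O1 on C7a one enone is a vinylogous ester, and with the methoxy group on C5 the other is an α-alkoxy enone. Three contiguous stereocentres lie in the five-membered ring: C2 (R) and C3 (S), whose aryl and methyl groups are cis, and the all-carbon quaternary C3a (S), whose allyl group stands on the opposite face. The dienone is one allyl shift away from an aromatic ring: heat, acid or low-valent metals can move the allyl group from C3a to C5, O6 or C7. The enol ether is sensitive to aqueous acid, the terminal alkene rules out hydrogenation, and the benzylic C2–O bond of the less stable cis arrangement should not be ionised. The real difficulty is the quaternary stereocentre C3a, which must be made next to two tertiary stereocentres without letting the ring aromatise, together with the cis C2/C3 pair. Seen as the arene it derives from, the skeleton is a cis-2-aryl-3-methyl-2,3-dihydrobenzofuran in which C3 hangs on arene carbon C3a and benzylic C2 on O1. A carbene centred on C3 is then 1,5 to the C2–H bond of an ortho benzyl ether, and the key step uses this relationship to close the oxygen ring and set C2 and C3 at once; O6, para to C3a, is the handle for the later allyl transfer.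

## Logic of the disconnections

12 ⇒ 11. The C7–H bond is traced back to a C7–Br bond; no skeletal bond is cut. The bromine is a placeholder that occupies the ortho carbon C7 while the allyl group is moved. The gain is that the regiochemistry of the dearomatisation becomes a matter of structure. The forward step must reduce a vinylic C–Br bond without touching the dienone, the enol ether or the allyl group.

11 ⇒ 10. The C3a–CH2 bond of the allyl group is cut and the allyl group is returned to O6, which rearomatises the six-membered ring. C3a is para to O6, so the quaternary centre can come from an ambident phenoxide, and the cis-disubstituted ring next to it can direct the face. The gain is the loss of the quaternary stereocentre and of the dienone; an ordinary aryl allyl ether remains. The forward step must deliver the allyl group to the para carbon only, on the face away from the C3 methyl group, and its catalyst must leave the C–Br bond alone.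

10 ⇒ 9. The C2–C3 bond is cut, which opens the five-membered ring and removes both stereocentres: C3 becomes a diazo carbon and C2 the methylene of an ortho benzylic ether. The cut follows the 1,5 relationship between C3 and the C2–H bond. The gain is an achiral precursor in which the two arenes are joined by an ether only. The forward step must be a catalyst-controlled C–H insertion that gives the cis pair in one absolute sense and outruns the hydride shift of the methyl group.

9 ⇒ 8 ⇒ 7. The C=N2 unit is traced through the hydrazone to a C=O group. This places the carbene carbon at the oxidation level of an acetyl group. The forward steps are a condensation and a mild dehydrogenation that spare the aryl bromide, the allyl ether and the benzylic ether.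

7 ⇒ 5 + 6. The O–CH2 bond of the benzylic ether is cut. The trimethoxyphenyl ring and C2 come from 6 in one piece. The forward step must alkylate a hydroxyl that is hydrogen-bonded to the carbonyl group and flanked by bromine.

5 ⇒ 3 + 4. The O6–allyl bond is cut. The forward step must alkylate the para hydroxyl and leave the chelated ortho hydroxyl free.

3 ⇒ 2. The C–Br bond is cut. The forward step must brominate the one position between the two hydroxyls.

2 ⇒ 1. The aryl–acetyl C–C bond is cut. The forward step must acylate the ring carbon that is ortho to one hydroxyl and para to the other, which fixes the 2,4,5-oxygen pattern around the future C3a.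

## Other disconnections considered

Alternative 1: The cut is the C3a–C7a bond of the six-membered ring, with O1–C7a left to be closed later, so that the carbocycle is built around the quaternary carbon instead of being carved out of an arene.
- Forward key step: cyclobutenone A2, whose alkenyl arm already contains C2, C3, the allyl group and the future C3a, would open on heating to a dienylketene. A 6π-electrocyclisation would join the ketene carbon to the disubstituted alkene terminus and give the 6,6-disubstituted cyclohexa-2,4-dienone A1. Removal of the silyl group and acid would then close O1 onto C7a and free the C6 carbonyl by loss of the isopropyl group, leading to 12.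
- In its favour: the quaternary centre, the ring and the differentiated 5-methoxy/6-oxo pattern appear in one neutral step. There is no contest between ortho and para positions of a phenoxide, hence no blocking group and no reductive last step; on this point it is better than the chosen plan. No diazo compound is handled.
- Against it here: C3a would be set only by 1,2-induction from C3 across a freely rotating bond, since the two helical conformers of the dienylketene lead to the two C3a epimers. A1 is a linearly conjugated dienone that can dimerise by Diels–Alder reaction and can pass its allyl group on by a Cope shift at the temperature of its formation. The (1R,2S) side chain with its trisubstituted alkenyl metal has to be made first.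
- Comparison: both plans reach the same dienone, Alternative 1 without an aromatic detour. A pericyclic cascade under substrate control stands against a catalyst-controlled carbene insertion; control of C2/C3 by aldol-type chemistry would be the equal of the key step in reliability. The alternative is convergent but is expected to need more steps in its longest line than the nine of the chosen route.

Alternative 2: The cuts are C3a–C4 and C7–C7a: the six-membered ring is annulated onto the preformed oxygen ring at the oxidation level of a lactone.
- Forward key step: the enolate of the cis lactone A4 would add to the 2-methoxy enone A5 (C3a–C4). After proton transfer the methyl ketone enolate would acylate the lactone carbonyl (C7–C7a), and reclosure of the freed alkoxide onto the 1,3-dicarbonyl unit would give the bicyclic vinylogous ester A3. A3 would then be dehydrogenated to the phenol A6, brominated at C7 and O-allylated, which is 10, so the route joins the chosen plan before step 8.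
- In its favour: C2 and C3 come from well-established lactone chemistry and no carbene with a β-hydrogen is involved. On control of the cis pair it is the equal of the chosen plan and arguably more predictable.
- Against it here: A5 polymerises easily, and the first-formed enolate is the α-methoxy one, not the one needed for the Claisen step. Acylation at a lactone carbonyl is reversible ring-opening chemistry. The C3a and C5 stereocentres made in the annulation are destroyed by the aromatisation. Direct allylation of A3 would go to C5 or C7 rather than to the γ-carbon C3a, so the dearomatising allyl transfer and its blocking group are still needed.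
- Comparison: it ends at the same arene as the chosen plan and trades one catalytic C–H insertion for an anionic tandem. It is longer, because a chiral lactone must be prepared and three further operations are needed to reach 10, which the chosen route reaches in seven steps from 1.

Alternative 3: The cut is the C5–C6 bond, with the C4=C5 double bond seen as the result of a later elimination.
- Forward key step: A8 is a tetrahydrofuran that carries the quaternary C3a (allyl and a 2-methoxy-2-(phenylsulfonyl)ethyl arm) and an exocyclic alkoxy-acrylate at C7a. A strong amide base would generate the α-methoxy-α-sulfonyl carbanion at C5, which attacks the ester carbon C6 (Dieckmann-type closure) to give the β-keto sulfone A7. Loss of the sulfonyl group as sulfinate across C4–C5 would then give 12.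
- In its favour: the quaternary centre would be set early by alkylating a lactone enolate on the face opposite to the C3 methyl group, a dependable 1,2-induction. On C3a control it is the equal of, or better than, the allyl transfer of the chosen plan. The ring never passes through an arene, so nothing has to be blocked.
- Against it here: A7 has no acidic hydrogen between carbonyl and sulfone, so the acylation lacks the usual thermodynamic sink and can reverse. Turning a hindered α-quaternary lactone carbonyl into the (E)-configured exocyclic acrylate of A8 is a hard step in itself. The elimination must remove a C4 hydrogen that the carbonyl group does not activate. The sequence is long and linear.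
- Comparison: it builds the dienone directly and without a halogen, which is better. It relies on anionic C–C bond formation of uncertain thermodynamics where the chosen plan uses an irreversible carbene insertion. In step economy it is clearly behind.

Key step: step 7

Assumption: Rh2(PTAD)4 is used as the enantiomer that delivers the (2R,3S) configuration of 10.

## Route

Step 1
Reactants: 1 4-methoxyresorcinol (4-methoxybenzene-1,3-diol)
Product: 2 1-(2,4-dihydroxy-5-methoxyphenyl)ethanone
Conditions: AcOH, BF3·OEt2 (solvent and promoter), 90 °C
Reagents that add atoms: acetic acid, CC(=O)O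
Why: Friedel–Crafts (Nencki-type) C-acylation of a resorcinol: C6 of 1 is the only position ortho to one hydroxyl and para to the other that does not lie between two oxygens, so the acetyl group enters there; the product is held as a boron chelate, which stops a second acylation.

Step 2
Reactants: 2 1-(2,4-dihydroxy-5-methoxyphenyl)ethanone
Product: 3 1-(3-bromo-2,4-dihydroxy-5-methoxyphenyl)ethanone
Conditions: NBS (1.0 equiv), MeCN, 0 °C
Reagents that add atoms: N-bromosuccinimide, O=C1CCC(=O)N1Br
Why: Electrophilic aromatic bromination: C3 is ortho to both hydroxyls and is the only strongly activated free position (C6 is meta to both and next to the acetyl group); one equivalent at 0 °C avoids bromination of the methyl ketone.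

Step 3
Reactants: 3 1-(3-bromo-2,4-dihydroxy-5-methoxyphenyl)ethanone; 4 allyl bromide
Product: 5 1-[4-(allyloxy)-3-bromo-2-hydroxy-5-methoxyphenyl]ethanone
Conditions: K2CO3 (1.1 equiv), acetone, 56 °C
Reagents that add atoms: none
Why: Williamson ether synthesis with regioselection by hydrogen bonding: the 2-hydroxyl is tied to the carbonyl oxygen and is the poorer nucleophile, so a weak base and one equivalent of 4 should alkylate the 4-hydroxyl only.

Step 4
Reactants: 5 1-[4-(allyloxy)-3-bromo-2-hydroxy-5-methoxyphenyl]ethanone; 6 3,4,5-trimethoxybenzyl chloride
Product: 7 1-[4-(allyloxy)-3-bromo-5-methoxy-2-[(3,4,5-trimethoxybenzyl)oxy]phenyl]ethanone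
Conditions: K2CO3, KI (10 mol%), DMF, 70 °C
Reagents that add atoms: none
Why: Williamson ether synthesis on the remaining chelated, hindered phenol, which needs a dipolar aprotic solvent, heat and in situ conversion of 6 into the benzylic iodide (Finkelstein exchange); the benzylic electrophile cannot eliminate.

Step 5
Reactants: 7 1-[4-(allyloxy)-3-bromo-5-methoxy-2-[(3,4,5-trimethoxybenzyl)oxy]phenyl]ethanone
Product: 8 (E)-{1-[4-(allyloxy)-3-bromo-5-methoxy-2-[(3,4,5-trimethoxybenzyl)oxy]phenyl]ethylidene}hydrazine (the free hydrazone of 7; the C=N geometry is of no consequence)
Conditions: N2H4·H2O (10 equiv), AcOH (cat.), EtOH, 80 °C, under argon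
Reagents that add atoms: hydrazine (used as hydrate), NN
Why: Condensation of a ketone with hydrazine to the N-unsubstituted hydrazone; the large excess of hydrazine keeps azine formation down and the inert atmosphere avoids diimide reduction of the allyl group.

Step 6
Reactants: 8 (E)-{1-[4-(allyloxy)-3-bromo-5-methoxy-2-[(3,4,5-trimethoxybenzyl)oxy]phenyl]ethylidene}hydrazine
Product: 9 1-[4-(allyloxy)-3-bromo-5-methoxy-2-[(3,4,5-trimethoxybenzyl)oxy]phenyl]-1-diazoethane (obtained as a cold filtered solution and taken on at once)
Conditions: activated MnO2 (8 equiv), CH2Cl2, 0 °C; filtration through Celite under argon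
Reagents that add atoms: none
Why: Dehydrogenation of a free hydrazone to the diazoalkane by MnO2 (hydrazone oxidation); an aryl alkyl diazomethane should be stable enough in cold solution to be separated from the oxidant, and neither the aryl bromide nor the ethers are oxidised.

Step 7
Reactants: 9 1-[4-(allyloxy)-3-bromo-5-methoxy-2-[(3,4,5-trimethoxybenzyl)oxy]phenyl]-1-diazoethane
Product: 10 (2R,3S)-6-(allyloxy)-7-bromo-5-methoxy-3-methyl-2-(3,4,5-trimethoxyphenyl)-2,3-dihydrobenzofuran (aryl and methyl cis)
Conditions: Rh2(PTAD)4 [dirhodium tetrakis((1-adamantyl)(phthalimido)acetate)] (1 mol%) of the required handedness, CH2Cl2, 0 °C to rt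
Reagents that add atoms: none
Why: The catalyst expels N2 from 9 and forms a rhodium carbene at C3 flanked by two donors (the aryl ring and the methyl group), so it is weakly electrophilic and long-lived enough to select the best C–H bond. Insertion is a concerted, asynchronous three-centre process with hydride-transfer character: the benzylic C2–H bond of the ortho ether, activated by the ether oxygen and by the trimethoxyphenyl ring, is delivered to the carbene carbon through a five-membered transition state (C3, C3a, C7a, O1, C2) as the C2–C3 bond forms. The closest known reaction type is the dirhodium-carboxylate-catalysed intramolecular insertion of hydrazone-derived donor/donor carbenes into benzylic ether C–H bonds, which gives cis-2,3-disubstituted 2,3-dihydrobenzofurans. The one ring closed is the five-membered oxygen ring, and it closes by a 1,5 C–H insertion (carbene carbon counted as 1, C2 as 5), the mode preferred by metal carbenes because its transition state is free of strain. C2 and C3 are created together: their cis relationship comes from the compact transition state in which the C2 aryl group and the carbene methyl group both point away from the carboxylate wall, and their absolute sense from the chiral pocket of the four adamantyl-phthalimido carboxylates, which selects one enantiotopic benzylic hydrogen and one carbene face. The step needs chemoselectivity for insertion over the 1,2-hydride shift of the methyl group (to a styrene), over cyclopropanation of the allyl ether and over attack on the arenes; the substrate secures this by the hydridic, doubly activated C2–H bond, by the flanking bromine, which turns the benzyloxy group out of the ring plane towards the carbene, and by the para position of the allyl ether, which cannot reach the carbene within the molecule.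

Step 8
Reactants: 10 (2R,3S)-6-(allyloxy)-7-bromo-5-methoxy-3-methyl-2-(3,4,5-trimethoxyphenyl)-2,3-dihydrobenzofuran
Product: 11 (2R,3S,3aS)-3a-allyl-7-bromo-5-methoxy-3-methyl-2-(3,4,5-trimethoxyphenyl)-3,3a-dihydrobenzofuran-6(2H)-one (allyl trans to the methyl and aryl groups)
Conditions: Pd2(dba)3 (2.5 mol%), P(OPh)3 (20 mol%), toluene, 60 °C
Reagents that add atoms: none
Why: Proposed new method: zerovalent palladium ionises the aryl allyl ether of 10 to an η3-allylpalladium cation and the phenoxide; return to oxygen is degenerate and both ortho carbons are blocked (C5 by methoxy, C7 by bromine), so product can accumulate only by attack of the para carbon C3a (para to O6 and ortho to O1, the most nucleophilic carbon of a 3-alkoxyphenoxide) on the allyl terminus from the face opposite the cis C3-methyl/C2-aryl pair, which sets C3a as S and gives a dienone stabilised as a vinylogous ester; the electron-poor phosphite ligand is chosen because it supports allylic ionisation but is slow to insert into the C–Br bonds of 10 and 11; the closest known reaction types are the Tsuji–Trost O-to-C allyl transfer of allyl enol ethers and aryl allyl ethers and the palladium-catalysed intramolecular para-dearomatising allylation of phenols.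

Step 9
Reactants: 11 (2R,3S,3aS)-3a-allyl-7-bromo-5-methoxy-3-methyl-2-(3,4,5-trimethoxyphenyl)-3,3a-dihydrobenzofuran-6(2H)-one
Product: 12 (2R,3S,3aS)-3a-allyl-5-methoxy-3-methyl-2-(3,4,5-trimethoxyphenyl)-3,3a-dihydrobenzofuran-6(2H)-one (target)
Conditions: Pd(OAc)2 (5 mol%), PPh3 (10 mol%), HCO2Na (1.5 equiv), DMF, 50 °C
Reagents that add atoms: none
Why: Palladium-catalysed hydrodehalogenation with formate: oxidative addition into the activated C–Br bond of the α-bromo enone, bromide/formate exchange, decarboxylation to a palladium hydride and C–H reductive elimination; no stereocentre is involved, and the mild temperature is meant to keep the hydride away from the terminal alkene and the dienone.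

## Compound list

1 | 4-methoxyresorcinol (4-methoxybenzene-1,3-diol) | COc1ccc(O)cc1O | starting material
2 | 1-(2,4-dihydroxy-5-methoxyphenyl)ethanone | CC(=O)c1cc(OC)c(O)cc1O | intermediate
3 | 1-(3-bromo-2,4-dihydroxy-5-methoxyphenyl)ethanone | CC(=O)c1cc(OC)c(O)c(Br)c1O | intermediate
4 | allyl bromide (3-bromoprop-1-ene) | C=CCBr | starting material
5 | 1-[4-(allyloxy)-3-bromo-2-hydroxy-5-methoxyphenyl]ethanone | CC(=O)c1cc(OC)c(OCC=C)c(Br)c1O | intermediate
6 | 3,4,5-trimethoxybenzyl chloride | COc1cc(CCl)cc(OC)c1OC | starting material
7 | 1-[4-(allyloxy)-3-bromo-5-methoxy-2-[(3,4,5-trimethoxybenzyl)oxy]phenyl]ethanone | CC(=O)c1cc(OC)c(OCC=C)c(Br)c1OCc1cc(OC)c(OC)c(OC)c1 | intermediate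
8 | (E)-{1-[4-(allyloxy)-3-bromo-5-methoxy-2-[(3,4,5-trimethoxybenzyl)oxy]phenyl]ethylidene}hydrazine | C/C(=N\N)c1cc(OC)c(OCC=C)c(Br)c1OCc1cc(OC)c(OC)c(OC)c1 | intermediate
9 | 1-[4-(allyloxy)-3-bromo-5-methoxy-2-[(3,4,5-trimethoxybenzyl)oxy]phenyl]-1-diazoethane | CC(=[N+]=[N-])c1cc(OC)c(OCC=C)c(Br)c1OCc1cc(OC)c(OC)c(OC)c1 | intermediate
10 | (2R,3S)-6-(allyloxy)-7-bromo-5-methoxy-3-methyl-2-(3,4,5-trimethoxyphenyl)-2,3-dihydrobenzofuran | C=CCOc1c(Br)c2O[C@@H](c3cc(OC)c(OC)c(OC)c3)[C@@H](C)c2cc1OC | intermediate
11 | (2R,3S,3aS)-3a-allyl-7-bromo-5-methoxy-3-methyl-2-(3,4,5-trimethoxyphenyl)-3,3a-dihydrobenzofuran-6(2H)-one | C=CC[C@]12C=C(OC)C(=O)C(Br)=C1O[C@@H](c1cc(OC)c(OC)c(OC)c1)[C@H]2C | intermediate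
12 | (2R,3S,3aS)-3a-allyl-5-methoxy-3-methyl-2-(3,4,5-trimethoxyphenyl)-3,3a-dihydrobenzofuran-6(2H)-one | C=CC[C@]12C=C(OC)C(=O)C=C1O[C@@H](c1cc(OC)c(OC)c(OC)c1)[C@H]2C | target

## Step count and least certain steps

Total step count: 9. Steps 6 and 7 are run back to back without purification of 9. Longest linear sequence: 9 steps from 1; 4 and 6 enter as single building blocks.

Step 8 (allyl transfer from O6 to C3a). Several things may go wrong:
- The ion pair may recombine only at oxygen, so that nothing is converted.
- Attack at a blocked ortho carbon followed by a Cope shift would erode the facial selectivity at C3a.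
- Palladium may insert into the activated C–Br bond of the product and be lost from the cycle.
- If the transfer is reversible, the equilibrium between aryl ether and dienone may not lie far enough on the dienone side.

The fallback uses known chemistry without a metal. It sets out from 10 and comes back at 11. 10 is heated in N,N-diethylaniline at about 180 °C. A Claisen [3,3] shift carries the allyl group from O6 to the methoxy-bearing ortho carbon C5 and gives the ortho-dienone (2R,3S,5R)-5-allyl-7-bromo-5-methoxy-3-methyl-2-(3,4,5-trimethoxyphenyl)-2,3-dihydrobenzofuran-6(5H)-one F1, which is not isolated. A Cope [3,3] shift then moves the allyl group suprafacially from C5 to C3a and gives 11 (para-Claisen rearrangement of a 2,6-disubstituted aryl allyl ether). Because ether, ortho-dienone and para-dienone interconvert at this temperature, the C3a epimer with the allyl group away from the C3 methyl group should be favoured as the less strained one. The price is the high temperature, at which loss of bromine from the ring is the side reaction to watch.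

Step 7 (key step). The most likely failure is the 1,2-shift of a methyl hydrogen to the carbene carbon, which leads to a styrene before the C–H insertion can take place. Azine formation from 9 and an insufficient enantioinduction for a methyl-substituted carbene are the other concerns.

The fallback sets out from 7 and comes back at 10; it replaces the carbene by a donor/acceptor one without β-hydrogens:
- Oxidative 1,2-aryl migration of the methyl ketone (PhI(OH)OTs, HC(OMe)3, MeOH, 50 °C) should give methyl 2-[4-(allyloxy)-3-bromo-5-methoxy-2-[(3,4,5-trimethoxybenzyl)oxy]phenyl]acetate F2.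
- Diazo transfer (4-acetamidobenzenesulfonyl azide, DBU, MeCN) gives methyl 2-[4-(allyloxy)-3-bromo-5-methoxy-2-[(3,4,5-trimethoxybenzyl)oxy]phenyl]-2-diazoacetate F3.
- Insertion into the same benzylic C–H bond with Rh2(S-PTTL)4 (dirhodium tetrakis[N-phthaloyl-(S)-tert-leucinate], or its mirror image as required) in toluene at −60 °C gives the cis ester methyl (2R,3S)-6-(allyloxy)-7-bromo-5-methoxy-2-(3,4,5-trimethoxyphenyl)-2,3-dihydrobenzofuran-3-carboxylate F4.
- Reduction with i-Bu2AlH at −78 °C, which avoids base and so epimerisation at C3, gives [(2R,3R)-6-(allyloxy)-7-bromo-5-methoxy-2-(3,4,5-trimethoxyphenyl)-2,3-dihydrobenzofuran-3-yl]methanol F5. The spatial arrangement is unchanged; only the descriptor changes.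
- Mesylation (MsCl, Et3N) gives [(2R,3R)-6-(allyloxy)-7-bromo-5-methoxy-2-(3,4,5-trimethoxyphenyl)-2,3-dihydrobenzofuran-3-yl]methyl methanesulfonate F6.
- LiBHEt3 in THF at 0 °C replaces the sulfonate by hydride and gives 10.

Step 9 (removal of bromine). The risk is loss of the allyl group. Zerovalent palladium may re-ionise the C3a–allyl bond of 11 or 12, driven by rearomatisation, and formate would then reduce the allyl fragment irreversibly. Palladium hydride may also reduce an enone or move the terminal double bond.

The fallback sets out from 10 and comes back at 12; it exchanges the blocking group for one that needs no reduction: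
- Bromine–lithium exchange (n-BuLi, THF, −78 °C) and quench with Me3SiCl give [(2R,3S)-6-(allyloxy)-5-methoxy-3-methyl-2-(3,4,5-trimethoxyphenyl)-2,3-dihydrobenzofuran-7-yl]trimethylsilane F7.
- The allyl transfer of step 8 then gives (2R,3S,3aS)-3a-allyl-5-methoxy-3-methyl-7-(trimethylsilyl)-2-(3,4,5-trimethoxyphenyl)-3,3a-dihydrobenzofuran-6(2H)-one F8.
- Ipso-protodesilylation of this α-silyl vinylogous ester (CF3CO2H, CH2Cl2, 0 °C) gives 12 without any hydride source. Protonation at C7 is assisted by O1 and by the β-silicon effect.

## Further compounds

F1 | step 8 | (2R,3S,5R)-5-allyl-7-bromo-5-methoxy-3-methyl-2-(3,4,5-trimethoxyphenyl)-2,3-dihydrobenzofuran-6(5H)-one | C=CC[C@]1(OC)C(=O)C(Br)=C2O[C@@H](c3cc(OC)c(OC)c(OC)c3)[C@@H](C)C2=C1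
F2 | step 7 | methyl 2-[4-(allyloxy)-3-bromo-5-methoxy-2-[(3,4,5-trimethoxybenzyl)oxy]phenyl]acetate | COC(=O)Cc1cc(OC)c(OCC=C)c(Br)c1OCc1cc(OC)c(OC)c(OC)c1
F3 | step 7 | methyl 2-[4-(allyloxy)-3-bromo-5-methoxy-2-[(3,4,5-trimethoxybenzyl)oxy]phenyl]-2-diazoacetate | COC(=O)C(=[N+]=[N-])c1cc(OC)c(OCC=C)c(Br)c1OCc1cc(OC)c(OC)c(OC)c1
F4 | step 7 | methyl (2R,3S)-6-(allyloxy)-7-bromo-5-methoxy-2-(3,4,5-trimethoxyphenyl)-2,3-dihydrobenzofuran-3-carboxylate | C=CCOc1c(Br)c2O[C@@H](c3cc(OC)c(OC)c(OC)c3)[C@@H](C(=O)OC)c2cc1OC
F5 | step 7 | [(2R,3R)-6-(allyloxy)-7-bromo-5-methoxy-2-(3,4,5-trimethoxyphenyl)-2,3-dihydrobenzofuran-3-yl]methanol | C=CCOc1c(Br)c2O[C@@H](c3cc(OC)c(OC)c(OC)c3)[C@@H](CO)c2cc1OC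
F6 | step 7 | [(2R,3R)-6-(allyloxy)-7-bromo-5-methoxy-2-(3,4,5-trimethoxyphenyl)-2,3-dihydrobenzofuran-3-yl]methyl methanesulfonate | C=CCOc1c(Br)c2O[C@@H](c3cc(OC)c(OC)c(OC)c3)[C@@H](COS(C)(=O)=O)c2cc1OC
F7 | step 9 | [(2R,3S)-6-(allyloxy)-5-methoxy-3-methyl-2-(3,4,5-trimethoxyphenyl)-2,3-dihydrobenzofuran-7-yl]trimethylsilane | C=CCOc1c([Si](C)(C)C)c2O[C@@H](c3cc(OC)c(OC)c(OC)c3)[C@@H](C)c2cc1OC
F8 | step 9 | (2R,3S,3aS)-3a-allyl-5-methoxy-3-methyl-7-(trimethylsilyl)-2-(3,4,5-trimethoxyphenyl)-3,3a-dihydrobenzofuran-6(2H)-one | C=CC[C@]12C=C(OC)C(=O)C([Si](C)(C)C)=C1O[C@@H](c1cc(OC)c(OC)c(OC)c1)[C@H]2C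
A1 | alternative 1 | (S)-6-allyl-6-[(1R,2S)-1-(tert-butyldimethylsilyloxy)-1-(3,4,5-trimethoxyphenyl)propan-2-yl]-3-isopropoxy-4-methoxycyclohexa-2,4-dienone | C=CC[C@@]1(C=C(OC)C(OC(C)C)=CC1=O)[C@H](C)[C@@H](O[Si](C)(C)C(C)(C)C)c1cc(OC)c(OC)c(OC)c1
A2 | alternative 1 | 4-[(3S,4R)-2-allyl-4-(tert-butyldimethylsilyloxy)-3-methyl-4-(3,4,5-trimethoxyphenyl)but-1-enyl]-3-isopropoxy-4-methoxycyclobut-2-enone (alkene geometry and ring C4 not fixed) | C=CCC(=CC1(OC)C(OC(C)C)=CC1=O)[C@H](C)[C@@H](O[Si](C)(C)C(C)(C)C)c1cc(OC)c(OC)c(OC)c1
A3 | alternative 2 | (2R,3S)-5-methoxy-3-methyl-2-(3,4,5-trimethoxyphenyl)-3,3a,4,5-tetrahydrobenzofuran-6(2H)-one (one C3a and C5 epimer drawn) | CO[C@H]1C[C@@H]2C(=CC1=O)O[C@@H](c1cc(OC)c(OC)c(OC)c1)[C@H]2C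
A4 | alternative 2 | (4S,5R)-4-methyl-5-(3,4,5-trimethoxyphenyl)dihydrofuran-2(3H)-one (cis) | O=C1C[C@H](C)[C@H](c2cc(OC)c(OC)c(OC)c2)O1
A5 | alternative 2 | 3-methoxybut-3-en-2-one | CC(=O)C(=C)OC
A6 | alternative 2 | (2R,3S)-5-methoxy-3-methyl-2-(3,4,5-trimethoxyphenyl)-2,3-dihydrobenzofuran-6-ol | Oc1cc2O[C@@H](c3cc(OC)c(OC)c(OC)c3)[C@@H](C)c2cc1OC
A7 | alternative 3 | 3a-allyl-5-methoxy-3-methyl-5-(phenylsulfonyl)-2-(3,4,5-trimethoxyphenyl)-3,3a,4,5-tetrahydrobenzofuran-6(2H)-one (C2, C3 and C3a arranged as in 12; one C5 epimer drawn) | C=CC[C@]12C[C@](OC)(S(=O)(=O)c3ccccc3)C(=O)C=C1O[C@@H](c1cc(OC)c(OC)c(OC)c1)[C@H]2C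
A8 | alternative 3 | methyl (E)-2-[3-allyl-3-[2-methoxy-2-(phenylsulfonyl)ethyl]-4-methyl-5-(3,4,5-trimethoxyphenyl)dihydrofuran-2(3H)-ylidene]acetate (ring stereocentres arranged as in 12; sulfone-bearing carbon not fixed) | C=CC[C@]1(CC(OC)S(=O)(=O)c2ccccc2)/C(=C\C(=O)OC)O[C@@H](c2cc(OC)c(OC)c(OC)c2)[C@H]1C
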